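The eta run is the one earlier flask I have, and at 2.7 equiv of reagent and 45 °C it read 10.6% of target after 5.00 h. I follow one substrate molecule through it. I take its chance of becoming target to go with the reagent present, so at 1.80 equiv and 45 °C a fresh molecule has a chance per hour p of 0.0141 h⁻¹, a reading that carries the scatter.

common to all: substrate 20 mM
- eta: reagent 2.7 equiv; temperature 45 °C; run made earlier
- Tuesday's: reagent 1.80 equiv; at 70 °C until 5.0 h, from then on at 20 °C; time 25 h
- Thursday's: reagent 1.80 equiv; temperature 45 °C; time 25 h
- Friday's: reagent 1.80 equiv; temperature 20 °C; time 25 h
- Saturday's: reagent 1.80 equiv; temperature 70 °C; time 25 h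

eta run (percent of the substrate charged)

| time / h | target / % |
|---|---|
| 1.00 | 1.5 |
| 2.00 | 4.2 |
| 3.00 | 6.6 |
| 4.00 | 8.1 |
| 5.00 | 10.6 |

(readings scatter by 0.5 percentage points)

- the numbers in the tables scatter by 0.5 percentage points (one standard deviation)
- the earlier runs do not show what temperature does; that part of a forecast is a guess

- the best flask by amount of target, in percent of the substrate charged; "all alike" if 1.5 percentage points covers them all (Tuesday's / Thursday's / Friday's / Saturday's / all alike)
- amount of target at the end, in percent of the substrate charged, Tuesday's
- amount of target at the end, in percent of the substrate charged, Thursday's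
- amount of target at the end, in percent of the substrate charged, Friday's
- amount of target at the end, in percent of the substrate charged, Saturday's

Thursday's flask has the eta run's temperature, so p applies to it directly. Over 25 h a molecule collects a summed chance X = pt of 0.353. If every molecule that reacts becomes target, the target is 1 − e^(−X), or 29.7%, and that is a little high, since I hold the reagent at its charge. Temperature is a guess, because the earlier runs do not show it. I take a factor of 7 from 45 °C to 70 °C, so Saturday's X is 2.47 and its target 91.6%.

The weak link is the word "every", since the eta run reads target and nothing else. I reforge it with a fork: let φ be the share of reacting molecules that become target. Then the chance of any exit is p/φ, and the target is φ(1 − e^(−X/φ)), which in a long, hot flask climbs towards φ. With φ at 0.5, Thursday's gives 25.3%, but Saturday's gives 49.6%. So I commit to Thursday's near 27%, and to Saturday's as the best flask with its amount open.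

The forecast picks Saturday's, with 78% there, 36% for Tuesday's, 27% for Thursday's and 4% for Friday's. Its reservation is “Saturday's should win, unless the target or reagent degrades when hot”.

Saturday's flask comes out best at 53.8% of target, against 31.0% for Tuesday's, 25.0% for Thursday's and 4.07% for Friday's.

    substrate + reagent → target (k = 2.81 L mol⁻¹ h⁻¹, Ea = 68.0 kJ mol⁻¹)
    substrate + reagent → isomer of the product (k = 2.05 L mol⁻¹ h⁻¹, Ea = 64.0 kJ mol⁻¹)
    target → over-reaction product (k = 3.37 × 10⁻⁵ h⁻¹, Ea = 126 kJ mol⁻¹)
    (constants at 70 °C)

In Saturday's flask 93.1% of the substrate has reacted, and the isomer of the product stands at 39.3%. Now p returns on Thursday's flask, where 55% of the substrate remains. Its summed chance of any exit is 0.598, and in Thursday's flask the target is a share φ (the selectivity) of 55.1% of the reacted substrate. The target's part of that sum is therefore 0.329, less than the X of 0.353 that held the reagent at its charge. Thursday's share of Saturday's reacted substrate comes to 51.3%.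

Readings and results are simulated for substances that don't exist.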